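Start from the small charge: nucleophile at 0.900 equiv, less than the free base in either flask.

| flask | electrophile | nucleophile | free base | time |
|---|---|---|---|---|
| Monday's | 0.30 M | 0.900 equiv | 3.00 equiv | 30 min |
| Sunday's | 0.30 M | 0.900 equiv | 1.50 equiv | 30 min |

    electrophile + nucleophile → acid set free + target (k1 = 0.48 M⁻¹ s⁻¹)
    nucleophile + acid set free ⇌ protonated nucleophile, settled at all times (K2 = 59 M⁻¹)
    target ⇌ isomer of the product (K3 = 0.52, k3 = 0.0032 s⁻¹)
    acid set free + free base ⇌ salt of the base (K4 = 110 M⁻¹, k4 = 0.51 M⁻¹ s⁻¹)
    free base ⇌ dormant form (K5 = 0.29, k5 = 0.0055 s⁻¹)

1. part of the electrophile that has reacted at the end, Monday's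
2. part of the electrophile that has reacted at the end, Sunday's
3. what raising the equivalents of free base from its lowest to its highest value here does to the part of the electrophile that has reacted (changes below 5 percentage points count as none) (no change / it rises / it falls)

**Step one.** Each attack spends one nucleophile on one electrophile, so nucleophile is the limiting reagent. Reckon 90.0%: this is the ceiling C, nucleophile charged over electrophile charged, and it is the same in both flasks.

**Step two.** Ask whether the time reaches C. Let h be the half-life of electrophile under that attack, with nucleophile as charged: 0.0891 min. Go to logarithms: the time lies 2.53 powers of ten above h.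

**Step three.** Watch the acid set free, which can hold nucleophile as protonated nucleophile, reversibly. In Sunday's flask, the equilibrium constant times the charge is 16 for nucleophile and 50 for free base, so free base stands 0.495 of a power of ten higher.

**Step four.** Test the leaner flask, Sunday's. As an estimate, put its charge at balance with dormant form and count no salt: that gives 1.16 equiv of free base, above the 0.900 equiv of acid that C sets free.

**Step five.** Commit: both flasks reach C, so the trend is no change, under the margin of 5 percentage points.

The forecast gave 90% for Monday's and 89.8% for Sunday's, with no change, holding that “doubling the base only gets there sooner”.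

The simulation gives 90.0% for Monday's and 90.0% for Sunday's, a change of 0 points: no change.

Hold h against the time: Sunday's flask shows electrophile at 10.0% after 15.0 min and 10.0% after 30.0 min, with nucleophile at 0% at the end. Left for 300 min, Sunday's flask stands at 90.0%, the figure of C.

Now carry C to a neighbour of Sunday's flask charged with 0.360 equiv of nucleophile: scaled to that charge, C gives 36.0%. The neighbour gives 36.0%, with 64% of its electrophile left and nucleophile at 0%.

(Its constants were drawn at random within sensible limits; the result is computed.)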